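**Plan**

- Retrosynthesis: remove the enol-ether methyl and the formyl carbon of the side chain, then the C7 methyl (C7 becomes a ketone), then delete the C8 methylene and the 8a-hydroxyl, so that ring A becomes the cyclopentanone of a bicyclic 1,3-diketone (C7 and C1 carbonyls on C8a).
- Enabling feature: C8a, the ring-fusion carbinol of ring A (C4a, C5, C6, C7, C8, C8a), is α to the C1 ketone of ring B and separated from the C7 carbinol carbon only by C8. The C7–C8–C8a–C1 array is the 1,4-dioxygenation pattern left by one-carbon homologation of a 1,3-dicarbonyl, which also frees C8a as an enolate for hydroxylation.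
- Further cuts: C2–OH (Rubottom oxidation), C4a–C8a and C3–C4 (intramolecular Diels–Alder), C7–C8a (Claisen acylation; these two carbons are directly bonded before the homologation), and the two C=C bonds (Wittig).
- Forward: two Wittig enones are joined to a 1,3-diketone; its silyl enol ether closes ring B and a five-membered ring in one cycloaddition; the five-membered ring is then expanded to ring A with hydroxylation at C8a; methyl addition and side-chain completion follow.
- Stereochemistry: the sec-butyl centre comes from (S)-2-methylbutan-1-ol and C5 from (R)-2-methylsuccinate. C4a, C4 and C3 come from the endo Diels–Alder transition state steered by C5, C2 from epoxidation anti to sec-butyl, C8a from oxygen delivery by the C2 alkoxide, and C7 from equatorial methyl attack.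

Key step: step 8

Remark: atom labels C1 to C8a in the text are those of the target decalin (ring B = C1, C2, C3, C4, C4a, C8a) and denote the same carbons in every intermediate; β is the face carrying the three hydroxyl groups (H-4a is α); names in the compound list use each compound's own locants.

Assumption: the 1,3-diketones 12 and 16 are written as diketo tautomers although they should be largely enolized, and 16 is drawn cis-fused at its epimerizable ring-fusion carbon.

**Step 1**
Reactants: 1 (S)-2-methylbutan-1-ol; 2 3-(triphenylphosphoranylidene)butan-2-one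
Product: 4 (3E,5S)-3,5-dimethylhept-3-en-2-one, via (S)-2-methylbutanal 3 (not isolated)
Conditions: (2,2,6,6-tetramethylpiperidin-1-yl)oxyl (TEMPO, cat.), PhI(OAc)2, CH2Cl2, rt; then 2, 40 °C
Reagents that add atoms: none
Why: Oxidation of the primary alcohol by the TEMPO oxoammonium cycle followed in the same flask by a Wittig reaction with the acyl-stabilized ylide should give the (E)-trisubstituted enone without isolation of the racemization-prone aldehyde; no stereocentre is formed and the (S) centre of 1 is carried through.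

**Step 2**
Reactants: 5 (2R)-4-tert-butoxy-2-methyl-4-oxobutanoic acid
Product: 6 tert-butyl (3R)-4-hydroxy-3-methylbutanoate
Conditions: BH3·SMe2, THF, 0 °C to rt; MeOH quench
Reagents that add atoms: none
Why: Chemoselective borane reduction of the free carboxylic acid in the presence of the tert-butyl ester should give the primary alcohol with the stereocentre untouched.

**Step 3**
Reactants: 6 tert-butyl (3R)-4-hydroxy-3-methylbutanoate; 2 3-(triphenylphosphoranylidene)butan-2-one
Product: 8 tert-butyl (3R,4E)-3,5-dimethyl-6-oxohept-4-enoate, via tert-butyl (3R)-3-methyl-4-oxobutanoate 7 (not isolated)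
Conditions: TEMPO (cat.), PhI(OAc)2, CH2Cl2, rt; then 2, 40 °C
Reagents that add atoms: none
Why: The same one-flask TEMPO oxidation and Wittig reaction as in step 1 exposes the α-stereocentre of aldehyde 7 only briefly to neutral conditions, and the stabilized ylide should give the (E)-enone.

**Step 4**
Reactants: 8 tert-butyl (3R,4E)-3,5-dimethyl-6-oxohept-4-enoate
Product: 9 (3R,4E)-3,5-dimethyl-6-oxohept-4-enoic acid
Conditions: CF3CO2H, CH2Cl2, 0 °C to rt
Reagents that add atoms: none
Why: Acid-mediated cleavage of the tert-butyl ester (loss of 2-methylpropene) frees the acid without base, which protects the γ-stereocentre of the enone from epimerization.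

**Step 5**
Reactants: 9 (3R,4E)-3,5-dimethyl-6-oxohept-4-enoic acid; 4 (3E,5S)-3,5-dimethylhept-3-en-2-one
Product: 12 (3E,5R,10E,12S)-3,5,10,12-tetramethyltetradeca-3,10-diene-2,7,9-trione, via acyl imidazole 10 (not isolated), via lithium enolate 11 (not isolated)
Conditions: 9, 1,1'-carbonyldiimidazole, THF, rt; separately 4 (3.3 equiv), LiN(i-Pr)2 (3.3 equiv), THF, −78 °C; add the first solution to the second, −78 to −40 °C; AcOH
Reagents that add atoms: none
Why: Claisen-type C-acylation of the kinetic α′-lithium enolate of methyl ketone 4 by the acyl imidazole should give the 1,3-diketone; the enolate is used in excess because imidazole and the acidic product each consume one equivalent, and no stereocentre is formed.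

**Step 6**
Reactants: 12 (3E,5R,10E,12S)-3,5,10,12-tetramethyltetradeca-3,10-diene-2,7,9-trione
Product: 14 (3R,3aS,4R,5S,7aS)-4-acetyl-5-[(2S)-butan-2-yl]-3,4,6-trimethyl-7-[(trimethylsilyl)oxy]-2,3,3a,4,5,7a-hexahydro-1H-inden-1-one, via silyl enol ether 13 (not isolated)
Conditions: N,O-bis(trimethylsilyl)acetamide, toluene, rt; then 2,6-di-tert-butyl-4-methylphenol (cat.), 140 °C, sealed tube
Reagents that add atoms: N,O-bis(trimethylsilyl)acetamide CC(=N[Si](C)(C)C)O[Si](C)(C)C
Why: Silylation of the enolized 1,3-diketone gives the (Z)-2-silyloxy diene (the regioisomeric enol ether is funnelled in by 1,5-silyl shift), which should undergo an intramolecular Diels–Alder reaction with the tethered (E)-enone through the acetyl-endo transition state that leads to the trans-fused hydrindanone; the C5 methyl group sits anti to the diene on the forming five-membered ring (allylic strain), so C4a, C4 and C3 are set relative to C5 and the (E) geometry fixes methyl and acetyl at C4.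

**Step 7**
Reactants: 14 (3R,3aS,4R,5S,7aS)-4-acetyl-5-[(2S)-butan-2-yl]-3,4,6-trimethyl-7-[(trimethylsilyl)oxy]-2,3,3a,4,5,7a-hexahydro-1H-inden-1-one
Product: 16 (3R,3aS,4R,5R,6S,7aS)-4-acetyl-5-[(2S)-butan-2-yl]-6-hydroxy-3,4,6-trimethylhexahydro-1H-indene-1,7(7aH)-dione, via silyloxy epoxide 15 (not isolated)
Conditions: dimethyldioxirane, acetone/CH2Cl2, −78 to −40 °C; then Et3N·3HF, THF, 0 °C
Reagents that add atoms: dimethyldioxirane CC1(C)OO1
Why: In this Rubottom oxidation, dimethyldioxirane should epoxidize the electron-rich silyl enol ether on the face anti to the adjacent pseudoaxial sec-butyl group and fluoride then opens the silyloxy oxirane to the α-hydroxy ketone, which sets C2; the ring-fusion carbon C8a becomes part of an enolizable 1,3-diketone.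

**Step 8**
Reactants: 16 (3R,3aS,4R,5R,6S,7aS)-4-acetyl-5-[(2S)-butan-2-yl]-6-hydroxy-3,4,6-trimethylhexahydro-1H-indene-1,7(7aH)-dione
Product: 18 (2S,3R,4S,4aR,5R,8aR)-4-acetyl-3-[(2S)-butan-2-yl]-2,8a-dihydroxy-2,4,5-trimethyl-3,4,4a,5,6,8a-hexahydronaphthalene-1,7(2H,8H)-dione, via zinc enolate 17 (not isolated)
Conditions: Et2Zn (5 equiv), CH2I2 (3 equiv), CH2Cl2, 0 °C to rt; then EtZnOO-t-Bu (4 equiv, premixed from Et2Zn and anhydrous t-BuOOH in toluene), −40 to 0 °C; aq. NH4Cl
Reagents that add atoms: diiodomethane ICI; tert-butyl hydroperoxide CC(C)(C)OO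
Why: Proposed new method: Et2Zn deprotonates the 1,3-diketone (C8a) and the C2 hydroxyl of 16, the carbenoid EtZnCH2I transfers its methylene (the future C8) to C8a, the zinc-bound CH2 adds to the C7 carbonyl (3-exo-trig) to give a donor–acceptor cyclopropoxide, and strain-driven retro-aldol cleavage of the C7–C8a bond enlarges the cyclopentanone to the cyclohexanone ring A and releases the C8a=C1 zinc enolate 17. The closest known reaction type is the zinc-carbenoid chain extension and ring expansion of β-keto esters and 1,3-diketones to 1,4-dicarbonyl compounds with trapping of the zinc enolate in the same flask by aldehydes or iodine; what is new is the trapping by oxygen, for which the models are the oxidation of organozinc compounds by zinc alkylperoxides and peroxide epoxidations steered by a zinc alkoxide. No ring is closed for good: the cyclopropane is transient and ring A arises only by enlargement of the five-membered ring. The new stereocentre C8a is set by the C2 zinc alkoxide, which binds EtZnOO-t-Bu and sits pseudoaxial on the β face next to the enolate, so that oxygen should be delivered cis to the 2-oxygen and trans to H-4a (trans-decalin). The step needs carbonyl selection, secured because O-1 is held in a five-membered zinc chelate with O-2 and C1 is flanked by the quaternary C2 whereas attack at C7 relieves the cyclopentanone, and face selection, secured by the tether; a wrong 8a epimer would be the aldol epimer of 18 and could be equilibrated by retro-aldol/aldol on the zinc 2,8a-diolate.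

**Step 9**
Reactants: 18 (2S,3R,4S,4aR,5R,8aR)-4-acetyl-3-[(2S)-butan-2-yl]-2,8a-dihydroxy-2,4,5-trimethyl-3,4,4a,5,6,8a-hexahydronaphthalene-1,7(2H,8H)-dione
Product: 19 (2S,3R,4S,4aR,5R,7R,8aR)-4-acetyl-3-[(2S)-butan-2-yl]-2,7,8a-trihydroxy-2,4,5,7-tetramethyl-3,4,4a,5,6,7,8,8a-octahydronaphthalen-1(2H)-one
Conditions: MeMgBr (3.5 equiv), CH2Cl2/Et2O, −78 °C; aq. NH4Cl
Reagents that add atoms: methylmagnesium bromide C[Mg]Br
Why: Grignard addition should occur at the only unhindered ketone (C7), which is further activated by chelation to the magnesium 8a-alkoxide while the C1 ketone (flanked by two fully substituted carbons) and the neopentyl acetyl group react more slowly; the axial 8a-alkoxide blocks the axial trajectory, so methyl should enter equatorially and give the axial 7-hydroxyl cis to the 8a-hydroxyl.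

**Step 10**
Reactants: 19 (2S,3R,4S,4aR,5R,7R,8aR)-4-acetyl-3-[(2S)-butan-2-yl]-2,7,8a-trihydroxy-2,4,5,7-tetramethyl-3,4,4a,5,6,7,8,8a-octahydronaphthalen-1(2H)-one
Product: 20 (2S,3R,4S,4aR,5R,7R,8aR)-3-[(2S)-butan-2-yl]-2,7,8a-trihydroxy-4-[(2Z)-3-hydroxyprop-2-enoyl]-2,4,5,7-tetramethyl-3,4,4a,5,6,7,8,8a-octahydronaphthalen-1(2H)-one
Conditions: LiN(SiMe3)2 (4.5 equiv), THF, −78 °C; HCO2CH2CF3, −78 to 0 °C; aq. NH4Cl; then K2CO3, MeOH, 0 °C
Reagents that add atoms: 2,2,2-trifluoroethyl formate O=COCC(F)(F)F
Why: Crossed Claisen formylation of the lithium enolate of the acetyl group, the only enolizable carbonyl left (C1 has no α-hydrogen), with the reactive formate ester should give the hydroxymethylene ketone; formate esters formed on the tertiary alkoxides are cleaved by the methanolic carbonate work-up.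

**Step 11**
Reactants: 20 (2S,3R,4S,4aR,5R,7R,8aR)-3-[(2S)-butan-2-yl]-2,7,8a-trihydroxy-4-[(2Z)-3-hydroxyprop-2-enoyl]-2,4,5,7-tetramethyl-3,4,4a,5,6,7,8,8a-octahydronaphthalen-1(2H)-one
Product: 21 (2S,3R,4S,4aR,5R,7R,8aR)-3-[(2S)-butan-2-yl]-2,7,8a-trihydroxy-4-[(2E)-3-methoxyprop-2-enoyl]-2,4,5,7-tetramethyl-3,4,4a,5,6,7,8,8a-octahydronaphthalen-1(2H)-one
Conditions: Me2SO4, K2CO3, acetone, rt
Reagents that add atoms: dimethyl sulfate COS(=O)(=O)OC
Why: O-Methylation of the acidic hydroxymethylene ketone on its terminal oxygen (Williamson-type alkylation under weak base that leaves the three tertiary alcohols untouched) should give the vinylogous methyl ester, whose push–pull double bond equilibrates to the (E) isomer of the target.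

**Compound list**

1 | (S)-2-methylbutan-1-ol | CC[C@H](C)CO | starting material
2 | 3-(triphenylphosphoranylidene)butan-2-one | CC(=O)C(C)=P(c1ccccc1)(c1ccccc1)c1ccccc1 | starting material
3 | (S)-2-methylbutanal | CC[C@H](C)C=O | intermediate
4 | (3E,5S)-3,5-dimethylhept-3-en-2-one | CC[C@H](C)/C=C(\C)C(C)=O | intermediate
5 | (2R)-4-tert-butoxy-2-methyl-4-oxobutanoic acid | CC(C)(C)OC(=O)C[C@@H](C)C(O)=O | starting material
6 | tert-butyl (3R)-4-hydroxy-3-methylbutanoate | CC(C)(C)OC(=O)C[C@@H](C)CO | intermediate
7 | tert-butyl (3R)-3-methyl-4-oxobutanoate | CC(C)(C)OC(=O)C[C@@H](C)C=O | intermediate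
8 | tert-butyl (3R,4E)-3,5-dimethyl-6-oxohept-4-enoate | CC(C)(C)OC(=O)C[C@@H](C)/C=C(\C)C(C)=O | intermediate
9 | (3R,4E)-3,5-dimethyl-6-oxohept-4-enoic acid | OC(=O)C[C@@H](C)/C=C(\C)C(C)=O | intermediate
10 | 1-[(3R,4E)-3,5-dimethyl-6-oxohept-4-enoyl]-1H-imidazole (acyl imidazole) | O=C(C[C@@H](C)/C=C(\C)C(C)=O)n1ccnc1 | intermediate
11 | lithium (3E,5S)-3,5-dimethylhepta-1,3-dien-2-olate (lithium enolate of 4) | CC[C@H](C)/C=C(\C)C(=C)O[Li] | intermediate
12 | (3E,5R,10E,12S)-3,5,10,12-tetramethyltetradeca-3,10-diene-2,7,9-trione | CC[C@H](C)/C=C(\C)C(=O)CC(=O)C[C@@H](C)/C=C(\C)C(C)=O | intermediate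
13 | (3E,5R,8Z,10E,12S)-3,5,10,12-tetramethyl-9-[(trimethylsilyl)oxy]tetradeca-3,8,10-triene-2,7-dione (silyl enol ether) | CC[C@H](C)/C=C(\C)/C(O[Si](C)(C)C)=C/C(=O)C[C@@H](C)/C=C(\C)C(C)=O | intermediate
14 | (3R,3aS,4R,5S,7aS)-4-acetyl-5-[(2S)-butan-2-yl]-3,4,6-trimethyl-7-[(trimethylsilyl)oxy]-2,3,3a,4,5,7a-hexahydro-1H-inden-1-one | CC[C@H](C)[C@@H]1[C@](C)(C(C)=O)[C@H]2[C@H](C)CC(=O)[C@@H]2C(O[Si](C)(C)C)=C1C | intermediate
15 | 6,7-epoxide of 14 (silyloxy epoxide; oxirane oxygen on the face anti to the sec-butyl group) | CC[C@H](C)[C@@H]1[C@](C)(C(C)=O)[C@H]2[C@H](C)CC(=O)[C@@H]2[C@@]3(O[Si](C)(C)C)O[C@@]13C | intermediate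
16 | (3R,3aS,4R,5R,6S,7aS)-4-acetyl-5-[(2S)-butan-2-yl]-6-hydroxy-3,4,6-trimethylhexahydro-1H-indene-1,7(7aH)-dione | CC[C@H](C)[C@@H]1[C@](C)(C(C)=O)[C@H]2[C@H](C)CC(=O)[C@H]2C(=O)[C@@]1(C)O | intermediate
17 | bis(ethylzinc) derivative of ring-expanded 18 lacking the 8a-oxygen (C8a=C1 zinc enolate, C2 zinc alkoxide) | CC[C@H](C)[C@@H]1[C@](C)(C(C)=O)[C@H]2[C@H](C)CC(=O)CC2=C(O[Zn]CC)[C@@]1(C)O[Zn]CC | intermediate
18 | (2S,3R,4S,4aR,5R,8aR)-4-acetyl-3-[(2S)-butan-2-yl]-2,8a-dihydroxy-2,4,5-trimethyl-3,4,4a,5,6,8a-hexahydronaphthalene-1,7(2H,8H)-dione | CC[C@H](C)[C@@H]1[C@](C)(C(C)=O)[C@H]2[C@H](C)CC(=O)C[C@]2(O)C(=O)[C@@]1(C)O | intermediate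
19 | (2S,3R,4S,4aR,5R,7R,8aR)-4-acetyl-3-[(2S)-butan-2-yl]-2,7,8a-trihydroxy-2,4,5,7-tetramethyl-3,4,4a,5,6,7,8,8a-octahydronaphthalen-1(2H)-one | CC[C@H](C)[C@@H]1[C@](C)(C(C)=O)[C@H]2[C@H](C)C[C@@](C)(O)C[C@]2(O)C(=O)[C@@]1(C)O | intermediate
20 | (2S,3R,4S,4aR,5R,7R,8aR)-3-[(2S)-butan-2-yl]-2,7,8a-trihydroxy-4-[(2Z)-3-hydroxyprop-2-enoyl]-2,4,5,7-tetramethyl-3,4,4a,5,6,7,8,8a-octahydronaphthalen-1(2H)-one (hydroxymethylene ketone) | CC[C@H](C)[C@@H]1[C@](C)(C(=O)/C=C\O)[C@H]2[C@H](C)C[C@@](C)(O)C[C@]2(O)C(=O)[C@@]1(C)O | intermediate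
21 | (2S,3R,4S,4aR,5R,7R,8aR)-3-[(2S)-butan-2-yl]-2,7,8a-trihydroxy-4-[(2E)-3-methoxyprop-2-enoyl]-2,4,5,7-tetramethyl-3,4,4a,5,6,7,8,8a-octahydronaphthalen-1(2H)-one | CC[C@H](C)[C@@H]1[C@](C)(C(=O)/C=C/OC)[C@H]2[C@H](C)C[C@@](C)(O)C[C@]2(O)C(=O)[C@@]1(C)O | target

**Step count and risks**

Total step count: 11. Longest linear sequence: 10 steps (5 → 6 → 8 → 9 → 12 → 14 → 16 → 18 → 19 → 20 → 21; steps 2 to 11).

Steps most likely to fail:

1. Step 8 (proposed new method). Oxygen transfer from the zinc peroxide to the ring-fusion zinc enolate may lose to protonation or to undirected attack on the α face, and the carbenoid may insert at the wrong carbonyl. Fallback with known chemistry, setting out from 16: the zinc-carbenoid ring expansion is run in its established tandem form with an iodine quench (Et2Zn, CH2I2, CH2Cl2; then I2) to give the 8a-iodo analogue of 18 F1. DBU then removes hydrogen iodide to give the ring A enedione F2 (C8=C8a). A Mukaiyama-type radical hydration (Mn(dpm)3 cat., PhSiH3, O2, i-PrOH; then P(OEt)3) should add hydrogen to the less substituted C8 and oxygen to the tertiary C8a radical, and the route is rejoined at 18. Any 8a epimer is an aldol epimer and can be equilibrated by retro-aldol/aldol with K2CO3 in MeOH.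

2. Step 6. The thermal cycloaddition may show poor endo/exo or π-facial selectivity, or the silyl enol ether may be lost at 140 °C. Fallback, setting out from 12: a silyl triflate-mediated intramolecular double Michael reaction (t-BuMe2SiOTf, Et3N, CH2Cl2, −78 to 0 °C) closes the two rings stepwise (Mukaiyama–Michael, then Michael) through compact low-temperature transition states. It should give the tert-butyldimethylsilyl analogue of 14 F3, which is oxidized under the step 7 conditions (dimethyldioxirane; Et3N·3HF) and rejoins the route at 16.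

3. Step 9. The Grignard reagent may also add to the side-chain methyl ketone, or the magnesium ketolate may open by retro-aldol. Fallback, setting out from 18: a Corey–Chaykovsky reaction with dimethylsulfoxonium methylide (Me3S(O)I, NaH, DMSO), a reversible, sterically selective and weakly basic reagent, should attack only the unhindered C7 ketone from the equatorial side and give the 7-spiro-epoxide of 18 F4. PhSNa in EtOH opens the oxirane at its CH2 to the 7-[(phenylsulfanyl)methyl] analogue of 19 F5, and desulfurization with Raney Ni (deactivated with acetone) rejoins the route at 19.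

**Further compounds**

F1 | step 8 | 8a-iodo analogue of 18 (iodine in place of the 8a-hydroxyl; 8a configuration not controlled) | CC[C@H](C)[C@@H]1[C@](C)(C(C)=O)[C@H]2[C@H](C)CC(=O)CC2(I)C(=O)[C@@]1(C)O
F2 | step 8 | enedione: 8,8a-didehydro-8a-deoxy analogue of 18 | CC[C@H](C)[C@@H]1[C@](C)(C(C)=O)[C@H]2[C@H](C)CC(=O)C=C2C(=O)[C@@]1(C)O
F3 | step 6 | tert-butyldimethylsilyl analogue of 14 | CC[C@H](C)[C@@H]1[C@](C)(C(C)=O)[C@H]2[C@H](C)CC(=O)[C@@H]2C(O[Si](C)(C)C(C)(C)C)=C1C
F4 | step 9 | 7-spiro-epoxide of 18 (oxirane oxygen axial, cis to the 8a-hydroxyl) | CC[C@H](C)[C@@H]1[C@](C)(C(C)=O)[C@H]2[C@H](C)C[C@@]3(OC3)C[C@]2(O)C(=O)[C@@]1(C)O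
F5 | step 9 | 7-[(phenylsulfanyl)methyl] analogue of 19 (sulfide in place of one hydrogen of the 7-methyl group) | CC[C@H](C)[C@@H]1[C@](C)(C(C)=O)[C@H]2[C@H](C)C[C@@](CSc3ccccc3)(O)C[C@]2(O)C(=O)[C@@]1(C)O
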